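## The problem

Eudesmane numbering is used throughout: ring A is C1–C5 plus C10, ring B is C5–C10, C14 is the methyl on C10, C15 the methyl on C4, and C11–C13 the side chain on C7 (C12 carboxyl, C13 methylene). β is the face of C14.

The target is a Δ4-octalin with a tetrasubstituted C4=C5 alkene and a quaternary C10. It carries an allylic (E)-3-methylpent-2-enoate at C3, a methyl acrylate unit at C7 and an acetate at C8. The configuration is 3S,7R,8R,10R (3β-O, 7β-C, 8β-O, 10β-Me). C10 is the one centre that no neighbour can set, and it is the centre that can set the others. Its axial methyl shields the β face of a C3 and of a C8 carbonyl, so hydride enters from α and leaves the 3β and 8β oxygens. C7, being α to a C8 ketone, can be equilibrated to the equatorial 7β position.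

The cis 7,8 pattern is that of an opened cis-fused 12,8-lactone, so the γ-hydroxy ester will tend to re-close. The acrylate is a Michael acceptor, and neither the acetate nor the C3 enoate survives enolate bases or hydride. The C3 allylic oxygen ionises towards a diene under acid. These groups therefore have to arrive late and in a fixed order.

The enabling feature is that C14 sits on C10 next to C5 of the C4=C5 alkene, with an oxygen at C3. A C5–C10–C14 cyclopropane flanked by a C3 ketone is a masked 10-methyl-4-en-3-one, and that cyclopropane can be delivered face-selectively from a C3 hydroxyl that is homoallylic to a C5=C10 alkene. A C5=C10 alkene with oxygen at C3 and C8 is what Birch reduction of a 6-methoxytetralin leaves, so the asymmetric problem reduces to one secondary carbinol on a tetralin.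

## Retrosynthesis

**C3 ester.** Cutting the O3–acyl bond of target 37 gives allylic alcohol 35 and (E)-3-methylpent-2-enoic acid 36. This cut comes last because the enoate cannot pass through any enolate, hydride or hydroxide step. Alcohol 35 is six carbons and one geometry-sensitive alkene simpler. The forward step must acylate an equatorial allylic alcohol without ionising it and without isomerising the acid.

**C8 acetate and the open ester.** Removing the acetyl group (34 to 32, with the C3 oxygen as a silyl ether) and reconnecting O8 to C12 leads to the α-methylene cis-lactone 30. Carrying the lactone keeps the C8 oxygen and the C12 carboxyl mutually protected through all strongly basic steps. An open hydroxy ester would need an extra protecting group on O8 and would be exposed to re-closure several times instead of once. The forward sequence must saponify without conjugate addition, methylate the carboxylate under neutral conditions, and acetylate faster than the ring re-closes.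

**C11=C13.** Cutting the C11–C13 bond of 30 leads through Mannich base 27 to the saturated lactone 24. The iminium route is preferred to a selenoxide elimination because, in a cis-fused lactone, syn elimination towards H-7 gives the endocyclic butenolide; elimination of a CH2–NMe3+ group can only give the exocyclic alkene.

**C8–H and C7–C11.** Lactone 24 comes from keto ester 22 by reduction at C8. Keto ester 22 comes from ketone 18 and methyl bromoacetate 19 by cutting C7–C11. C7 is α to the C8 carbonyl, so this is the natural enolate polarity, the two-carbon electrophile is commercial, and the quaternary C10 discourages enolisation towards C9. The forward steps must deprotonate at C7, not C9, converge on the equatorial 7β chain, and deliver hydride from the α face.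

**C3 oxygen.** Ketone 18 goes back through ketal 17 and allylic alcohol 15 to enone ketal 14 (cutting C3–H). The C3 ketone is reduced while C8 is still masked, so the two carbonyls are never free together. The silyl ether is chosen to survive LiN(i-Pr)2, LiBH(s-Bu)3 and KOH and to leave with fluoride beside an acetate and an acrylate.

**Enone to cyclopropyl ketone.** Re-forming the C5–C14 bond of 14 in place of C4=C5 gives cyclopropyl ketone 13, and from it alcohol 12. The neighbouring disconnection, a Robinson annulation across C4=C5 and C1–C10, would need an enantioselective Michael addition to create C10. Here C10 is created by an intramolecular delivery whose sense follows from a carbinol. The forward step must protonate C14 and break only C5–C14.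

**Key disconnection.** Cutting C10–C14 and C5–C14 of 12 gives homoallylic alcohol 9 and diiodomethane 10. Alcohol 9 has two stereocentres instead of four and no quaternary carbon. The forward reaction must add methylene to a tetrasubstituted alkene on the β face only.

**Ring B oxidation level.** Ketal 9 goes back through the 1-methoxy-1,4-diene 7 to the anisole 6 (Birch retron: C5=C10 is the ring-fusion alkene that dissolving-metal reduction leaves). Converting the enol ether directly to the dioxolane avoids a free β,γ-unsaturated ketone.

**Carbinol and C15.** Cutting C3–O and C4–H of 6 (syn hydroboration, anti-Markovnikov, hence trans) gives dihydronaphthalene 4. Cutting C4–C15 gives 6-methoxy-1-tetralone 1 and methylmagnesium bromide 2. Both carbocycles are therefore purchased and the only asymmetric reagent acts on a simple styrene-type alkene.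

## Roads not taken

**Alternative 1:** Cutting C1–C2 and C5–C10 in a retro-Diels–Alder sense leads from the tricyclic silyl enol ether A2 to the triene lactone A1. In A1 a 2-silyloxy diene arm on C7 and a methallyl group on C8 are held on a trans γ-lactone. Heating A1 would close rings A and B at once and create C10.
- Merits: two rings and the quaternary centre form in one step, the C3 oxygen and C15 arrive regiodefined, and C12 and O8 are in place from the start, so no C7 alkylation is needed. In bonds formed per step this is better than the chosen plan, whose key step closes only a three-membered ring.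
- Weak points: the dienophile is an unactivated 1,1-disubstituted alkene and the diene terminus is trisubstituted, so high temperatures beside a silyl enol ether are to be expected. The facial outcome at C10 relative to the lactone rests on tether conformation. The trans lactone of A2 places O8 on the α face, so C8 must later be inverted by opening, oxidation and reduction. The alkene emerges as C3=C4 and has to be moved to C4=C5 by a Saegusa-type oxidation with Pd(OAc)2 and a reduction. A1 itself, with two stereocentres and a sensitive diene, is not a short target.
- Comparison: the chosen plan sets commercial carbocycles and a single controlling carbinol against this convergence, and C8 comes out right the first time.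

**Alternative 2:** Cutting C7–C8 leads from the 8-keto acrylate A4 to the ring-A aldehyde A3, which carries a (Z)-2-(bromomethyl)enoate arm. A triazolium-derived carbene would turn the C8 aldehyde into an acyl anion equivalent that adds to C7 and expels bromide, closing ring B and releasing the C11=C13 methylene.
- Merits: A4 already contains the C8 ketone and the finished acrylate. The lactone detour (methylenation and re-opening) disappears, and only reduction, acetylation, desilylation and acylation would remain. After the key step this road is clearly shorter than the chosen one.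
- Weak points: A3 still needs C10 and the tetrasubstituted alkene made enantioselectively by other means, so the hardest centre is postponed, not solved. The allylic bromide can alkylate the free carbene. Aliphatic acyl anion additions to β-substituted acceptors are slow. In A4, H-7 is α to the ketone and allylic to the acrylate, so base can move C11=C13 into conjugation as C7=C11. The later C8 reduction must spare the acrylate.
- Comparison: the chosen plan sets against the shorter end-game a secure origin for C10 and reaction types that are each established on this substrate class.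

**Alternative 3:** Cutting C7–C11 leads from the cis-fused lactol ether A6 to the mixed bromoacetal A5 of a 4,6-dien-8β-ol. A tin-hydride-mediated Ueno–Stork cyclisation would add the C11 radical 5-exo to C7 and reduce the resulting allyl radical at C6.
- Merits: the cis 7,8 relation is enforced by the ring closure itself, with no enolate regiochemistry and no epimerisation step. On this one point the road is better than the chosen plan, which relies on thermodynamic control at C7 and on hydride selectivity at C8.
- Weak points: hydrogen transfer to the allyl radical can occur at C4 as well as C6, which would move the alkene to C5=C6 and create an uncontrolled C4 centre. Stoichiometric tin is needed. A6 must be hydrolysed and oxidised to the lactone beside an acid-labile allylic silyl ether. The same methylenation and opening end-game then follows, so nothing is saved there. C10 again needs a separate asymmetric solution.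
- Comparison: the chosen plan answers the stereocontrol advantage with two strongly substrate-biased steps (equatorial preference at C7, syn-axial methyl at C8) and addresses C10 directly.

Key step: step 5

Assumption: IpcBH2 prepared from (+)-α-pinene is taken to attack alkene 4 with the facial sense it shows towards 1-methylcyclohexene, which corresponds to the (1S,2S) alcohol 6; were the sense opposite, the borane from (−)-α-pinene would be used and nothing else changes.

## Route

Step 1
Reactants: 1 6-methoxy-1-tetralone; 2 methylmagnesium bromide
Product: 4 7-methoxy-4-methyl-1,2-dihydronaphthalene, via tertiary benzylic alcohol 3 (not isolated)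
Conditions: MeMgBr, THF, 0 °C → rt; then 2 M aq. HCl, rt
Reagents that add atoms: methylmagnesium bromide C[Mg]Br
Why: Grignard addition to the aryl ketone, then acid dehydration of the tertiary p-methoxybenzylic alcohol, which ionises readily and loses a proton to the conjugated trisubstituted alkene; no stereocentre is formed.

Step 2
Reactants: 4 7-methoxy-4-methyl-1,2-dihydronaphthalene
Product: 6 (1S,2S)-6-methoxy-1-methyl-1,2,3,4-tetrahydronaphthalen-2-ol (trans), via tetralinyl isopinocampheyl borane 5 (not isolated)
Conditions: IpcBH2 [from (+)-α-pinene], THF, −25 °C; then NaOH, H2O2, H2O, 0 °C → rt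
Reagents that add atoms: hydrogen peroxide OO
Why: Asymmetric hydroboration–oxidation of a trisubstituted cyclic alkene with monoisopinocampheylborane; boron goes to the non-benzylic carbon and H and B add syn, which fixes the trans relation of methyl and hydroxyl, while the chiral borane selects the alkene face and so the absolute configuration (oxidation proceeds with retention); enantiomeric purity can be raised by recrystallisation of 6 or of a crystalline ester.

Step 3
Reactants: 6 (1S,2S)-6-methoxy-1-methyl-1,2,3,4-tetrahydronaphthalen-2-ol
Product: 7 (1S,2S)-6-methoxy-1-methyl-1,2,3,4,5,8-hexahydronaphthalen-2-ol (enol ether C7=C8 and ring-fusion alkene C5=C10 in eudesmane numbering)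
Conditions: Li, NH3 (l), t-BuOH, THF, −78 → −33 °C
Reagents that add atoms: none
Why: Birch reduction of an alkyl-substituted anisole gives the 1-methoxy-1,4-diene in which the methoxy-bearing and the two ring-fusion carbons stay sp2; the homobenzylic alkoxide is inert and neither stereocentre is touched.

Step 4
Reactants: 7 (1S,2S)-6-methoxy-1-methyl-1,2,3,4,5,8-hexahydronaphthalen-2-ol; 8 ethylene glycol
Product: 9 3β-hydroxy-4α-methyl-5(10)-ene 8-(ethylene ketal), i.e. (5'S,6'S)-5'-methyl-3',4',5',6',7',8'-hexahydro-1'H-spiro[1,3-dioxolane-2,2'-naphthalen]-6'-ol
Conditions: HOCH2CH2OH, p-TsOH·H2O (cat.), CH2Cl2, 0 °C → rt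
Reagents that add atoms: ethylene glycol OCCO
Why: Acid-catalysed transketalisation of the enol ether (protonation at C7, capture of the oxocarbenium ion by the diol, loss of methanol) gives the dioxolane without passing through a free β,γ-unsaturated ketone, so the tetrasubstituted C5=C10 alkene stays in place under the mild acid.

Step 5
Reactants: 9 3β-hydroxy-4α-methyl-5(10)-ene 8-(ethylene ketal); 10 diiodomethane
Product: 12 3β-hydroxy-4α-methyl-5β,10β-methano 8-(ethylene ketal) (cyclopropane C5–C10–C14 on the β face, cis to the hydroxyl), via ethylzinc alkoxide 11 (not isolated)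
Conditions: Et2Zn, CH2I2, CH2Cl2, −10 °C → rt
Reagents that add atoms: diiodomethane ICI
Why: Et2Zn converts the hydroxyl of 9 into the ethylzinc alkoxide 11 and, with CH2I2, forms EtZnCH2I; the alkoxide oxygen binds the carbenoid and the methylene is transferred to C5=C10 through a concerted, syn, butterfly-type transition state, so C10–C14 and C5–C14 form together. The closest known reaction type is the hydroxyl-directed Simmons–Smith cyclopropanation (Furukawa conditions) of cyclic homoallylic alcohols, as established for 3-hydroxy-5(10)-ene steroids, which react cis to the hydroxyl. The three-membered ring closes in a single [2+1] methylene transfer, not by stepwise ring closure. Both new stereocentres, C5 and C10, are controlled by the C3 carbinol: allylic 1,2-strain between the C4 methyl and C6 places the 4α-methyl pseudo-axial, which puts the trans 3β-oxygen axial over the β face of the alkene. The same pseudo-axial methyl shields the α face of C5, so tether and steric shielding point the same way. The selectivity required is facial (β over α) on a tetrasubstituted alkene; there is no competing alkene, and an excess of carbenoid compensates for the low reactivity of the hindered double bond. The dioxolane is expected to tolerate the weakly Lewis-acidic zinc species at this temperature.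

Step 6
Reactants: 12 3β-hydroxy-4α-methyl-5β,10β-methano 8-(ethylene ketal)
Product: 13 4α-methyl-5β,10β-methano-3-one 8-(ethylene ketal)
Conditions: Dess–Martin periodinane, CH2Cl2, 0 °C → rt
Reagents that add atoms: none
Why: Dess–Martin oxidation of a secondary alcohol under near-neutral conditions that spare the ketal and the cyclopropane; the C4 centre, now α to the ketone, is removed in the next step.

Step 7
Reactants: 13 4α-methyl-5β,10β-methano-3-one 8-(ethylene ketal)
Product: 14 (10R)-4,10β-dimethyl-4-en-3-one 8-(ethylene ketal) (11,12,13-trinoreudesm-4-ene-3,8-dione 8-ketal)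
Conditions: HCl (anhydrous), CHCl3, 0 °C
Reagents that add atoms: none
Why: Acid-catalysed homoconjugate opening of a cyclopropylmethyl ketone: enolisation towards C4 makes a vinylcyclopropane, protonation at the unsubstituted C14 breaks C5–C14 with the enol pushing electrons into C4=C5, so C14 stays on C10 as the β-methyl and the conjugated enone forms; water is excluded to keep the dioxolane, and the C10 configuration is that set in step 5.

Step 8
Reactants: 14 (10R)-4,10β-dimethyl-4-en-3-one 8-(ethylene ketal)
Product: 15 (3S,10R)-3β-hydroxy-4,10β-dimethyl-4-ene 8-(ethylene ketal)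
Conditions: NaBH4, CeCl3·7H2O, MeOH, −40 → 0 °C
Reagents that add atoms: none
Why: Luche 1,2-reduction of the enone; hydride attacks axially from the α face, anti to the 10β-methyl, to give the quasi-equatorial 3β-alcohol, as is usual for 10β-methyl-4-en-3-ones.

Step 9
Reactants: 15 (3S,10R)-3β-hydroxy-4,10β-dimethyl-4-ene 8-(ethylene ketal); 16 tert-butyldimethylsilyl chloride
Product: 17 3β-(tert-butyldimethylsilyloxy)-4,10β-dimethyl-4-ene 8-(ethylene ketal)
Conditions: TBSCl, imidazole, DMF, rt
Reagents that add atoms: tert-butyldimethylsilyl chloride CC(C)(C)[Si](C)(C)Cl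
Why: Standard silylation of a secondary allylic alcohol; the TBS ether tolerates the amide base, hydride and hydroxide used later and is removed by fluoride.

Step 10
Reactants: 17 3β-(tert-butyldimethylsilyloxy)-4,10β-dimethyl-4-ene 8-(ethylene ketal)
Product: 18 3β-(tert-butyldimethylsilyloxy)-11,12,13-trinoreudesm-4-en-8-one (10β-methyl)
Conditions: PPTS (cat.), acetone–H2O, 50 °C
Reagents that add atoms: water O
Why: Mild acid hydrolysis of a cyclohexanone dioxolane; pyridinium tosylate is weak enough to leave the secondary allylic silyl ether un-ionised, and the C4=C5 alkene cannot move into conjugation with C8.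

Step 11
Reactants: 18 3β-(tert-butyldimethylsilyloxy)-11,12,13-trinoreudesm-4-en-8-one; 19 methyl bromoacetate
Product: 22 methyl 8-oxo-3β-(tert-butyldimethylsilyloxy)-13-noreudesm-4-en-12-oate (7β side chain, 7α-H), via C7 lithium enolate 20 (not isolated), via 7α-epimeric keto ester 21 (not isolated)
Conditions: LiN(i-Pr)2, THF, −78 °C; BrCH2CO2Me, DMPU, −78 → −30 °C; then MeOH, NaOMe (cat.), 0 °C → rt
Reagents that add atoms: methyl bromoacetate COC(=O)CBr
Why: Kinetic deprotonation occurs at C7 because the C9 hydrogens are neopentyl, next to quaternary C10; alkylation of the lithium enolate with the α-bromo ester is expected from the axial α direction, and methoxide equilibration through the enolate then converges on the equatorial 7β epimer.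

Step 12
Reactants: 22 methyl 8-oxo-3β-(tert-butyldimethylsilyloxy)-13-noreudesm-4-en-12-oate
Product: 24 3β-(tert-butyldimethylsilyloxy)-13-noreudesm-4-en-12,8β-olide (cis-fused γ-lactone, 7α-H, 8α-H), via lithium 8β-alkoxide 23 (not isolated)
Conditions: LiBH(s-Bu)3, THF, −78 °C → rt; then H2O
Reagents that add atoms: none
Why: The bulky hydride attacks the C8 ketone from the equatorial α direction, and axial β approach is in any case blocked by the syn-axial 10β-methyl, giving the axial 8β-alkoxide, which closes onto the adjacent equatorial methyl ester on warming (lactonisation) to the cis-fused lactone.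

Step 13
Reactants: 24 3β-(tert-butyldimethylsilyloxy)-13-noreudesm-4-en-12,8β-olide; 25 N,N-dimethylmethyleneiminium iodide
Product: 27 13-(dimethylamino)-3β-(tert-butyldimethylsilyloxy)eudesm-4-en-12,8β-olide (aminomethyl on the convex α face of the lactone, cis to H-7), via lactone lithium enolate 26 (not isolated)
Conditions: LiN(i-Pr)2, THF, −78 °C; Me2N=CH2+ I−, −78 °C → rt
Reagents that add atoms: N,N-dimethylmethyleneiminium iodide C=[N+](C)C.[I-]
Why: Mannich reaction of a lactone lithium enolate with Eschenmoser's salt; the electrophile enters from the convex face of the cis-fused bicycle, and the new C11 centre is of no consequence because it becomes sp2 in step 14.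

Step 14
Reactants: 27 13-(dimethylamino)-3β-(tert-butyldimethylsilyloxy)eudesm-4-en-12,8β-olide; 28 iodomethane
Product: 30 3β-(tert-butyldimethylsilyloxy)eudesma-4,11(13)-dien-12,8β-olide, via trimethylammonium iodide 29 (not isolated)
Conditions: MeI, MeOH, rt; then aq. NaHCO3, EtOAc, rt
Reagents that add atoms: none
Why: Quaternisation of the tertiary amine, then base-induced β-elimination of trimethylamine from the β-ammonio lactone (Hofmann-type, E1cB), which can only give the exocyclic C11=C13 alkene.

Step 15
Reactants: 30 3β-(tert-butyldimethylsilyloxy)eudesma-4,11(13)-dien-12,8β-olide; 28 iodomethane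
Product: 32 methyl 8β-hydroxy-3β-(tert-butyldimethylsilyloxy)eudesma-4,11(13)-dien-12-oate, via potassium hydroxy carboxylate 31 (not isolated)
Conditions: KOH, THF–H2O, 0 °C → rt; evaporate; MeI, DMF, 0 °C → rt
Reagents that add atoms: potassium hydroxide [K+].[OH-]; iodomethane CI
Why: Saponification by acyl–oxygen cleavage keeps the C8 configuration, and the hard hydroxide attacks the lactone carbonyl, after which the carboxylate is a poor Michael acceptor; SN2 methylation of the carboxylate in DMF makes the ester under neutral conditions, so the γ-hydroxy ester sees neither acid nor alkoxide, and the crude product is taken on at once.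

Step 16
Reactants: 32 methyl 8β-hydroxy-3β-(tert-butyldimethylsilyloxy)eudesma-4,11(13)-dien-12-oate; 33 acetic anhydride
Product: 34 methyl 8β-acetoxy-3β-(tert-butyldimethylsilyloxy)eudesma-4,11(13)-dien-12-oate
Conditions: Ac2O, DMAP, pyridine, CH2Cl2, 0 °C → rt
Reagents that add atoms: acetic anhydride CC(=O)OC(C)=O
Why: DMAP-catalysed acetylation of the axial secondary alcohol through the acetylpyridinium ion should outrun the uncatalysed intramolecular transesterification; once O8 is acetylated the ring can no longer re-close.

Step 17
Reactants: 34 methyl 8β-acetoxy-3β-(tert-butyldimethylsilyloxy)eudesma-4,11(13)-dien-12-oate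
Product: 35 methyl 8β-acetoxy-3β-hydroxyeudesma-4,11(13)-dien-12-oate
Conditions: Bu4NF, AcOH, THF, rt
Reagents that add atoms: none
Why: Fluoride-mediated desilylation buffered with acetic acid, so that neither the acetate nor the acrylate meets free alkoxide or fluoride base and the allylic alcohol is not exposed to strong acid.

Step 18
Reactants: 35 methyl 8β-acetoxy-3β-hydroxyeudesma-4,11(13)-dien-12-oate; 36 (E)-3-methylpent-2-enoic acid
Product: 37 methyl 8β-acetoxy-3β-[(E)-3-methylpent-2-enoyloxy]eudesma-4,11(13)-dien-12-oate (3S,7R,8R,10R), the target
Conditions: DCC, DMAP (cat.), CH2Cl2, 0 °C → rt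
Reagents that add atoms: (E)-3-methylpent-2-enoic acid CC/C(C)=C/C(=O)O
Why: Steglich esterification of the equatorial allylic alcohol; carbodiimide activation avoids the acid chloride and amine-base conditions that form vinylketenes, so the E geometry and conjugation of the acid should be kept, and C3 reacts with retention because only the O–H bond is broken.

## Compound list

1 | 6-methoxy-1-tetralone | COc1ccc2C(=O)CCCc2c1 | starting material
2 | methylmagnesium bromide | C[Mg]Br | starting material
3 | 6-methoxy-1-methyl-1,2,3,4-tetrahydronaphthalen-1-ol (racemic tertiary alcohol) | CC1(O)CCCc2cc(OC)ccc12 | intermediate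
4 | 7-methoxy-4-methyl-1,2-dihydronaphthalene | CC1=CCCc2cc(OC)ccc12 | intermediate
5 | (trans-6-methoxy-1-methyltetralin-2-yl)(isopinocampheyl)borane, Ipc from (+)-α-pinene | C[C@H]1[C@H](B[C@H]3CCc4cc(OC)ccc4[C@@H]3C)C[C@@H]2C[C@H]1C2(C)C | intermediate
6 | (1S,2S)-6-methoxy-1-methyl-1,2,3,4-tetrahydronaphthalen-2-ol | C[C@@H]1[C@@H](O)CCc2cc(OC)ccc12 | intermediate
7 | (1S,2S)-6-methoxy-1-methyl-1,2,3,4,5,8-hexahydronaphthalen-2-ol | C[C@@H]1[C@@H](O)CCC2=C1CC=C(OC)C2 | intermediate
8 | ethylene glycol | OCCO | starting material
9 | 3β-hydroxy-4α-methyl-5(10)-ene 8-(ethylene ketal) | C[C@@H]1[C@@H](O)CCC2=C1CCC1(C2)OCCO1 | intermediate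
10 | diiodomethane | ICI | starting material
11 | ethylzinc alkoxide of 9 | C[C@@H]1[C@@H](O[Zn]CC)CCC2=C1CCC1(C2)OCCO1 | intermediate
12 | 3β-hydroxy-4α-methyl-5β,10β-methano 8-(ethylene ketal) | C[C@@H]1[C@@H](O)CC[C@@]23C[C@@]12CCC1(C3)OCCO1 | intermediate
13 | 4α-methyl-5β,10β-methano-3-one 8-(ethylene ketal) | C[C@@H]1C(=O)CC[C@@]23C[C@@]12CCC1(C3)OCCO1 | intermediate
14 | (10R)-4,10β-dimethyl-4-en-3-one 8-(ethylene ketal) | C1COC2(O1)CCC3=C(C)C(=O)CC[C@]3(C)C2 | intermediate
15 | (3S,10R)-3β-hydroxy-4,10β-dimethyl-4-ene 8-(ethylene ketal) | C1COC2(O1)CCC3=C(C)[C@@H](O)CC[C@]3(C)C2 | intermediate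
16 | tert-butyldimethylsilyl chloride | CC(C)(C)[Si](C)(C)Cl | starting material
17 | 3β-(tert-butyldimethylsilyloxy)-4,10β-dimethyl-4-ene 8-(ethylene ketal) | C1COC2(O1)CCC3=C(C)[C@@H](O[Si](C)(C)C(C)(C)C)CC[C@]3(C)C2 | intermediate
18 | 3β-(tert-butyldimethylsilyloxy)-11,12,13-trinoreudesm-4-en-8-one | O=C1CCC2=C(C)[C@@H](O[Si](C)(C)C(C)(C)C)CC[C@]2(C)C1 | intermediate
19 | methyl bromoacetate | COC(=O)CBr | starting material
20 | lithium enolate of 18 (C7=C8) | [Li]OC1=CCC2=C(C)[C@@H](O[Si](C)(C)C(C)(C)C)CC[C@]2(C)C1 | intermediate
21 | methyl 8-oxo-3β-(tert-butyldimethylsilyloxy)-13-noreudesm-4-en-12-oate, 7α side chain | COC(=O)C[C@@H]1CC2=C(C)[C@@H](O[Si](C)(C)C(C)(C)C)CC[C@]2(C)CC1=O | intermediate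
22 | methyl 8-oxo-3β-(tert-butyldimethylsilyloxy)-13-noreudesm-4-en-12-oate, 7β side chain | COC(=O)C[C@H]1CC2=C(C)[C@@H](O[Si](C)(C)C(C)(C)C)CC[C@]2(C)CC1=O | intermediate
23 | lithium 8β-alkoxide of the hydroxy ester | COC(=O)C[C@H]1CC2=C(C)[C@@H](O[Si](C)(C)C(C)(C)C)CC[C@]2(C)C[C@H]1O[Li] | intermediate
24 | 3β-(tert-butyldimethylsilyloxy)-13-noreudesm-4-en-12,8β-olide | O=C3C[C@H]1CC2=C(C)[C@@H](O[Si](C)(C)C(C)(C)C)CC[C@]2(C)C[C@H]1O3 | intermediate
25 | N,N-dimethylmethyleneiminium iodide | C=[N+](C)C.[I-] | starting material
26 | lithium enolate of lactone 24 | [Li]OC3=C[C@H]1CC2=C(C)[C@@H](O[Si](C)(C)C(C)(C)C)CC[C@]2(C)C[C@H]1O3 | intermediate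
27 | 13-(dimethylamino)-3β-(tert-butyldimethylsilyloxy)eudesm-4-en-12,8β-olide | CN(C)C[C@@H](C3=O)[C@H]1CC2=C(C)[C@@H](O[Si](C)(C)C(C)(C)C)CC[C@]2(C)C[C@H]1O3 | intermediate
28 | iodomethane | CI | starting material
29 | trimethylammonium iodide of 27 | C[N+](C)(C)C[C@@H](C3=O)[C@H]1CC2=C(C)[C@@H](O[Si](C)(C)C(C)(C)C)CC[C@]2(C)C[C@H]1O3.[I-] | intermediate
30 | 3β-(tert-butyldimethylsilyloxy)eudesma-4,11(13)-dien-12,8β-olide | C=C(C3=O)[C@H]1CC2=C(C)[C@@H](O[Si](C)(C)C(C)(C)C)CC[C@]2(C)C[C@H]1O3 | intermediate
31 | potassium 8β-hydroxy-3β-(tert-butyldimethylsilyloxy)eudesma-4,11(13)-dien-12-oate | C=C(C(=O)[O-])[C@H]1CC2=C(C)[C@@H](O[Si](C)(C)C(C)(C)C)CC[C@]2(C)C[C@H]1O.[K+] | intermediate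
32 | methyl 8β-hydroxy-3β-(tert-butyldimethylsilyloxy)eudesma-4,11(13)-dien-12-oate | C=C(C(=O)OC)[C@H]1CC2=C(C)[C@@H](O[Si](C)(C)C(C)(C)C)CC[C@]2(C)C[C@H]1O | intermediate
33 | acetic anhydride | CC(=O)OC(C)=O | starting material
34 | methyl 8β-acetoxy-3β-(tert-butyldimethylsilyloxy)eudesma-4,11(13)-dien-12-oate | C=C(C(=O)OC)[C@H]1CC2=C(C)[C@@H](O[Si](C)(C)C(C)(C)C)CC[C@]2(C)C[C@H]1OC(C)=O | intermediate
35 | methyl 8β-acetoxy-3β-hydroxyeudesma-4,11(13)-dien-12-oate | C=C(C(=O)OC)[C@H]1CC2=C(C)[C@@H](O)CC[C@]2(C)C[C@H]1OC(C)=O | intermediate
36 | (E)-3-methylpent-2-enoic acid | CC/C(C)=C/C(=O)O | starting material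
37 | methyl 8β-acetoxy-3β-[(E)-3-methylpent-2-enoyloxy]eudesma-4,11(13)-dien-12-oate | C=C(C(=O)OC)[C@H]1CC2=C(C)[C@@H](OC(=O)/C=C(\C)CC)CC[C@]2(C)C[C@H]1OC(C)=O | target

## Step count and risks

Total: 18 steps. Longest linear sequence: 18 steps, from 6-methoxy-1-tetralone 1 to target 37.

**Step 5 (key step).** Methylene transfer to the hindered tetrasubstituted alkene may be slow, and prolonged exposure to zinc iodide may cleave the ketal. Competing delivery from the ketal oxygens could also erode the facial selectivity. Fallback, from 9 back to 12: dibromocarbene is added under phase-transfer conditions (CHBr3, 50% aq. NaOH, BnEt3NCl), which tolerate the free hydroxyl and the ketal. Carbene addition does not depend on zinc coordination; its face is chosen by the pseudo-axial 4α-methyl and by the known syn-directing effect of a hydroxyl under these conditions. This should give the 14,14-dibromo-5β,10β-methano alcohol F1. Reduction of both C–Br bonds with Bu3SnH and AIBN in toluene at 80 °C then returns 12.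

**Step 2.** Facial discrimination by the chiral borane may be incomplete on this benzo-fused alkene, leaving material of insufficient enantiomeric purity. Fallback, from 4 back to 6: hydroboration with BH3·SMe2 and oxidation gives the racemic trans alcohol F2. A lipase-catalysed kinetic resolution (Candida antarctica lipase B, vinyl acetate) is expected to acylate the (2R) carbinol, giving the (1R,2R)-acetate F3 and leaving 6, which is separated and carried on.

**Step 7.** Adventitious water may cause loss of the dioxolane during the acid-mediated opening, or the opening may stall under strictly anhydrous conditions. Fallback, from 13 back to 14: aqueous HCl in THF is used deliberately, so that cyclopropane opening and ketal hydrolysis both go to completion and give (4aR)-1,4a-dimethyl-4,4a,7,8-tetrahydronaphthalene-2,6(3H,5H)-dione F4. The saturated C8 ketone is then re-ketalised selectively in the presence of the conjugated enone (ethylene glycol, PPTS, benzene, water removal), as is routine for saturated-ketone/enone pairs, returning 14.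

**Step 11.** Proton transfer between enolate and product may lead to deprotonation towards C9 or to double alkylation, and the reactive bromo ester may be consumed by the amide base. Fallback, from 18 back to 22: the ketone is condensed with pyrrolidine (molecular sieves, benzene) to the less substituted C7=C8 pyrrolidine enamine F5. This is alkylated with methyl bromoacetate in acetonitrile to the C7-alkylated iminium bromide F6, which is hydrolysed in the same flask with aqueous acetate buffer. Brief NaOMe equilibration then gives 22. Enamine alkylation is mono-selective and needs no strong base.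

**Step 16 (with step 15).** Re-closure of the γ-hydroxy ester to the lactone may compete with acetylation of the hindered axial hydroxyl. Fallback, from 30 back to 34, in which the carboxyl is held at the alcohol level while O8 is acetylated:
- i-Bu2AlH in CH2Cl2 at −78 °C reduces the lactone to the 8β,12-diol F7.
- The primary allylic hydroxyl is silylated selectively (Et3SiCl, imidazole, −40 °C) to the 12-O-triethylsilyl ether F8.
- Acetylation (Ac2O, DMAP, pyridine) gives the 8β-acetate F9.
- The triethylsilyl group is removed in the presence of the secondary TBS ether (PPTS, MeOH, 0 °C) to give the 12-hydroxy 8β-acetate F10.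
- MnO2 in CH2Cl2 oxidises the allylic alcohol to the 2-substituted acrolein F11.
- Pinnick oxidation (NaClO2, NaH2PO4, 2-methyl-2-butene) gives the acrylic acid F12.
- Me3SiCHN2 in MeOH–toluene gives 34.

## Further compounds

F1 | step 5 | 14,14-dibromo-3β-hydroxy-4α-methyl-5β,10β-methano 8-(ethylene ketal) | C[C@@H]1[C@@H](O)CC[C@@]23C(Br)(Br)[C@@]12CCC1(C3)OCCO1
F2 | step 2 | racemic trans-6-methoxy-1-methyl-1,2,3,4-tetrahydronaphthalen-2-ol | C[C@@H]1[C@@H](O)CCc2cc(OC)ccc12.C[C@H]1[C@H](O)CCc2cc(OC)ccc12
F3 | step 2 | (1R,2R)-6-methoxy-1-methyl-1,2,3,4-tetrahydronaphthalen-2-yl acetate | C[C@H]1[C@H](OC(C)=O)CCc2cc(OC)ccc12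
F4 | step 7 | (4aR)-1,4a-dimethyl-4,4a,7,8-tetrahydronaphthalene-2,6(3H,5H)-dione | O=C1CCC2=C(C)C(=O)CC[C@]2(C)C1
F5 | step 11 | pyrrolidine enamine of 18 (C7=C8) | C1CCN(C1)C1=CCC2=C(C)[C@@H](O[Si](C)(C)C(C)(C)C)CC[C@]2(C)C1
F6 | step 11 | C7-alkylated pyrrolidinium (iminium) bromide, 7α side chain | COC(=O)C[C@@H]1CC2=C(C)[C@@H](O[Si](C)(C)C(C)(C)C)CC[C@]2(C)CC1=[N+]1CCCC1.[Br-]
F7 | step 16 | 3β-(tert-butyldimethylsilyloxy)eudesma-4,11(13)-diene-8β,12-diol | C=C(CO)[C@H]1CC2=C(C)[C@@H](O[Si](C)(C)C(C)(C)C)CC[C@]2(C)C[C@H]1O
F8 | step 16 | 12-O-triethylsilyl ether of F7 | C=C(CO[Si](CC)(CC)CC)[C@H]1CC2=C(C)[C@@H](O[Si](C)(C)C(C)(C)C)CC[C@]2(C)C[C@H]1O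
F9 | step 16 | 8β-acetate of F8 | C=C(CO[Si](CC)(CC)CC)[C@H]1CC2=C(C)[C@@H](O[Si](C)(C)C(C)(C)C)CC[C@]2(C)C[C@H]1OC(C)=O
F10 | step 16 | 8β-acetoxy-3β-(tert-butyldimethylsilyloxy)eudesma-4,11(13)-dien-12-ol | C=C(CO)[C@H]1CC2=C(C)[C@@H](O[Si](C)(C)C(C)(C)C)CC[C@]2(C)C[C@H]1OC(C)=O
F11 | step 16 | 8β-acetoxy-3β-(tert-butyldimethylsilyloxy)eudesma-4,11(13)-dien-12-al | C=C(C=O)[C@H]1CC2=C(C)[C@@H](O[Si](C)(C)C(C)(C)C)CC[C@]2(C)C[C@H]1OC(C)=O
F12 | step 16 | 8β-acetoxy-3β-(tert-butyldimethylsilyloxy)eudesma-4,11(13)-dien-12-oic acid | C=C(C(=O)O)[C@H]1CC2=C(C)[C@@H](O[Si](C)(C)C(C)(C)C)CC[C@]2(C)C[C@H]1OC(C)=O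
A1 | alternative 1 | triene lactone: trans γ-lactone with the 2-silyloxy-diene arm on C7 and a methallyl group on C8 | O=C1C[C@@H](C/C=C(\C)C(=C)O[Si](C)(C)C(C)(C)C)[C@H](CC(C)=C)O1
A2 | alternative 1 | tricyclic silyl enol ether (trans-fused lactone, 10β-methyl, 5α-H) | O=C1C[C@H]2C[C@H]3C(C)=C(O[Si](C)(C)C(C)(C)C)CC[C@]3(C)C[C@@H]2O1
A3 | alternative 2 | ring-A C8 aldehyde carrying the (Z)-2-(bromomethyl)enoate arm | BrC/C(C(=O)OC)=C\CC1=C(C)[C@@H](O[Si](C)(C)C(C)(C)C)CC[C@]1(C)CC=O
A4 | alternative 2 | 8-keto acrylate with 7β side chain and 3β-silyloxy group | C=C(C(=O)OC)[C@H]1CC2=C(C)[C@@H](O[Si](C)(C)C(C)(C)C)CC[C@]2(C)CC1=O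
A5 | alternative 3 | mixed bromoacetal of the 3β-silyloxy-4,6-dien-8β-ol | CCOC(CBr)O[C@@H]1C[C@@]2(C)CC[C@H](O[Si](C)(C)C(C)(C)C)C(C)=C2C=C1
A6 | alternative 3 | cis-fused lactol ethyl ether with the C4=C5 alkene | CCOC1C[C@H]2CC3=C(C)[C@@H](O[Si](C)(C)C(C)(C)C)CC[C@]3(C)C[C@H]2O1
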